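The route rests on cutting the two bonds that flank the C8 carbinol: C7–C8 and C9–C10. C8 sits between the alkenyl carbon C7, which hangs on ring carbon C1 of the cyclohexane, and the C9 methylene leading to the C10=C11 alkene (later the epoxide); this is the pattern a vinylboron conjunctive coupling delivers. One palladium-catalysed operation joins a ring alkenyllithium, vinylboronic pinacol ester and isobutenyl triflate, forming both bonds and C8 as a stereodefined C–B bond. The precursor is the (S)-carvone-derived alkenyl iodide 13 with the all-cis C1, C5, C6 array, O5 as triethylsilyl and O6 as tert-butyldimethylsilyl ether, so the two hydroxyls stay distinguishable.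

Key step: step 9

**Locants and faces.** Ring: C1 (bears the side chain), C2 (CH2), C3, C4 (methyl-bearing), C5, C6. Chain: C7 (the carbon on C1 that carries =CH2), C8, C9, C10, C11 (gem-dimethyl carbon). β is the ring face carrying the C1 side chain, α the opposite face. In these locants the target is (1R,3S,4S,5S,6S,8S,10R): 3α-Cl, 4β-OH, 5β-O-angelate, 6β-OH. In (S)-carvone the isopropenyl-bearing carbon is C1, the carbonyl carbon C5 and the α′-methylene C6.

**Design remarks.**
- O5 and O6 carry different silyl groups (SiEt3, Si(t-Bu)Me2), so O5 can be freed alone to direct the ring epoxidation and to be acylated, and O6 is freed only afterwards.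
- KOTf is added to the coupling because the iodide left by the lithium–iodine exchange would otherwise block the cationic palladium intermediate.
- Chloride is introduced before the side-chain epoxide exists, and that epoxide is made last.

**Assumptions.**
- Both antipodes of the ferrocenyl bisphosphine are available; the one that gives the (8S) boronate 19 is used, to be fixed by a small trial coupling.
- The D-fructose-derived Shi ketone is expected to give the (10R) epoxide by the spiro transition-state model.

## Route

Step 1
Reactants: 1 (S)-carvone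
Product: 4 trans-6-hydroxycarvone (6α-OH), via silyl dienol ether 2 (not isolated), via 6-silyloxy ketone 3 (not isolated)
Conditions: LiN(iPr)2 (LDA), THF, −78 °C, then TMSCl; mCPBA, NaHCO3, CH2Cl2, −20 to 0 °C; 1 M HCl, THF, rt
Reagents that add atoms: mCPBA, O=C(OO)c1cccc(Cl)c1
Why: Rubottom oxidation, in which kinetic α′-deprotonation and silylation give the cross-conjugated silyl dienol ether and mCPBA epoxidises its electron-rich enol ether bond anti to the neighbouring isopropenyl group, so the C6 hydroxyl ends up trans (α) to the side chain.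

Step 2
Reactants: 4 trans-6-hydroxycarvone
Product: 6 cis-6-hydroxycarvone (6β-OH), via cis 4-nitrobenzoate 5 (not isolated)
Conditions: 4-nitrobenzoic acid, PPh3, DIAD, THF, 0 °C to rt; then MeOH, K2CO3, 0 °C
Reagents that add atoms: 4-nitrobenzoic acid, OC(=O)c1ccc(cc1)[N+](=O)[O-]
Why: Mitsunobu reaction, in which the C6 oxyphosphonium, activated by the adjacent carbonyl, is displaced by 4-nitrobenzoate with SN2 inversion so that the C6 oxygen becomes cis to the C1 side chain, and the activated ester is then methanolysed faster than C6 can enolise.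

Step 3
Reactants: 6 cis-6-hydroxycarvone
Product: 7 cis-6-(tert-butyldimethylsilyloxy)carvone
Conditions: TBSOTf, 2,6-lutidine, CH2Cl2, −78 °C
Reagents that add atoms: TBSOTf, CC(C)(C)[Si](C)(C)OS(=O)(=O)C(F)(F)F
Why: Silyl ether formation on a hindered secondary alcohol with the silyl triflate and a base too weak to enolise the ketone, so C6 keeps its configuration.

Step 4
Reactants: 7 cis-6-(tert-butyldimethylsilyloxy)carvone
Product: 8 allylic alcohol with 5β-OH and 6β-OTBS
Conditions: NaBH4, CeCl3·7H2O, MeOH, −78 °C, quenched cold with AcOH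
Reagents that add atoms: none
Why: Luche reduction gives 1,2-reduction of the enone, and hydride enters C5 from the α face, opposite the axial 6β-silyloxy group and the C1 side chain, so the new C5 hydroxyl is β and C1, C5, C6 are all-cis.

Step 5
Reactants: 8 allylic alcohol with 5β-OH and 6β-OTBS
Product: 9 bis-silyl ether (5β-OTES, 6β-OTBS)
Conditions: TESCl, imidazole, DMF, 0 °C
Reagents that add atoms: TESCl, CC[Si](Cl)(CC)CC
Why: Silyl ether formation at the free allylic C5 hydroxyl under weakly basic conditions at 0 °C, where the neighbouring silyl group does not migrate and no stereocentre is touched.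

Step 6
Reactants: 9 bis-silyl ether (5β-OTES, 6β-OTBS)
Product: 11 methyl ketone (acetyl group on C1), via C7 diol 10 (not isolated)
Conditions: OsO4 (2 mol%), NaIO4, 2,6-lutidine, dioxane/H2O, rt
Reagents that add atoms: NaIO4, [Na+].[O-]I(=O)(=O)=O; OsO4, O=[Os](=O)(=O)=O
Why: Lemieux–Johnson cleavage, in which OsO4 should dihydroxylate the unhindered 1,1-disubstituted C7 alkene faster than the trisubstituted ring alkene (shielded by the flanking triethylsilyloxy group and deactivated by the allylic oxygen), and NaIO4 cleaves the diol to the methyl ketone without touching a stereocentre.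

Step 7
Reactants: 11 methyl ketone (acetyl group on C1)
Product: 13 ring alkenyl iodide (1-iodoethenyl group on C1), via hydrazone 12 (not isolated)
Conditions: N2H4·H2O, Et3N, EtOH, 70 °C; concentrate; I2, 1,1,3,3-tetramethylguanidine, THF, 0 °C to rt
Reagents that add atoms: iodine, II
Why: Barton vinyl iodide synthesis, in which iodination of the hydrazone and loss of N2 give an α-iodo cation equivalent that the guanidine base deprotonates at the methyl group, leaving the 1,1-disubstituted alkenyl iodide and the C1 stereocentre untouched.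

Step 8
Reactants: 14 isobutyraldehyde
Product: 15 2-methylprop-1-en-1-yl trifluoromethanesulfonate
Conditions: Tf2O, 2,6-di-tert-butyl-4-methylpyridine, CH2Cl2, 0 °C to rt
Reagents that add atoms: Tf2O, O=S(=O)(OS(=O)(=O)C(F)(F)F)C(F)(F)F
Why: Enol triflate formation from an enolisable aldehyde, by O-triflation of the carbonyl and deprotonation of the α C–H by the hindered pyridine base, with no geometric isomers possible.

Step 9
Reactants: 13 ring alkenyl iodide; 16 vinylboronic acid pinacol ester; 15 2-methylprop-1-en-1-yl trifluoromethanesulfonate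
Product: 19 (8S) C8 pinacol boronate with the complete C1–C11 skeleton, via alkenyllithium 17 (not isolated), via boron ate complex 18 (not isolated)
Conditions: t-BuLi (2.0 equiv), Et2O, −78 °C; 16, −78 °C to rt; solvent changed to THF; 15, KOTf, Pd(OAc)2 (2 mol%), 1,1′-bis[(dimethylamino)(phenyl)methyl]-2,2′-bis[bis(4-methoxy-3,5-dimethylphenyl)phosphino]ferrocene (single antipode, 2.4 mol%), THF, 60 °C; crude 19 filtered through silica and used at once
Reagents that add atoms: none
Why: t-BuLi exchanges the C7–I bond and alkenyllithium 17 adds to boron of 16 to give the bis(alkenyl) ate complex 18; the cationic alkenylpalladium species formed from 15 by oxidative addition to zerovalent palladium binds the unsubstituted vinyl group, the C7 alkenyl group shifts 1,2 from boron to C8 as palladium bonds to C9, and reductive elimination joins C9 to C10. The closest known reaction type is the enantioselective palladium-catalysed conjunctive cross-coupling of bis(alkenyl)boron ate complexes with alkenyl triflates, which gives α-chiral allylic boronates. No ring is closed. The new C8 stereocentre is set by the chiral bisphosphine on palladium (catalyst control), because C8 belongs to the achiral vinyl acceptor and the bias from the ring stereocentres of the migrating group is expected to be weak. The step needs the vinyl group, not the C7 alkene, to be the acceptor and needs the metallate shift to outrun direct Suzuki-type transmetallation: the branched 1,1-disubstituted C7 alkene is a poor ligand for palladium while the bare vinyl group binds readily, the wide-bite-angle ligand favours the shift, and KOTf removes the iodide that would block the cationic palladium centre.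

Step 10
Reactants: 19 (8S) C8 pinacol boronate
Product: 20 (8S) allylic alcohol (C8–OH)
Conditions: NaOH (aq), H2O2, THF, 0 °C
Reagents that add atoms: hydrogen peroxide, OO
Why: Oxidation of the C–B bond by hydroperoxide, in which C8 migrates from boron to oxygen with retention, so the (8S) boronate gives the (8S) allylic alcohol without allylic transposition.

Step 11
Reactants: 20 (8S) allylic alcohol; 21 angelic acid
Product: 22 C8 angelate (5β-OTES, 6β-OTBS)
Conditions: 21, 2,4,6-trichlorobenzoyl chloride, Et3N, toluene, rt; then 20, 80 °C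
Reagents that add atoms: none
Why: Yamaguchi-type esterification through the mixed 2,4,6-trichlorobenzoic anhydride, run without a nucleophilic catalyst so that the Z enoate is not isomerised to the tiglate, and C8 is not touched.

Step 12
Reactants: 22 C8 angelate (5β-OTES, 6β-OTBS)
Product: 23 C8 angelate with free 5β-OH (6β-OTBS)
Conditions: PPTS, MeOH/CH2Cl2, 0 °C
Reagents that add atoms: none
Why: Selective desilylation, since acid-catalysed methanolysis removes the triethylsilyl ether far faster than the tert-butyldimethylsilyl ether and frees only the allylic C5 hydroxyl.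

Step 13
Reactants: 23 C8 angelate with free 5β-OH
Product: 24 3β,4β-epoxy alcohol
Conditions: VO(acac)2 (5 mol%), t-BuOOH, CH2Cl2, 0 °C to rt
Reagents that add atoms: tert-butyl hydroperoxide, CC(C)(C)OO
Why: Hydroxyl-directed epoxidation, in which the vanadium alkoxide of the C5 hydroxyl delivers the peroxide oxygen to the adjacent C3=C4 bond on the β face (setting C3 and C4), while the side-chain alkenes, which have no free allylic hydroxyl, are left alone.

Step 14
Reactants: 24 3β,4β-epoxy alcohol
Product: 25 chlorohydrin (3α-Cl, 4β-OH, 5β-OH, 6β-OTBS)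
Conditions: Ti(OiPr)4, Et2NH·HCl, CH2Cl2, rt
Reagents that add atoms: diethylammonium chloride, CC[NH2+]CC.[Cl-]
Why: Titanium-assisted opening of a 2,3-epoxy alcohol, in which titanium chelated between O5 and the epoxide oxygen activates the ring and chloride attacks the distal secondary C3 from the α face with inversion (trans-diaxial, Fürst–Plattner), giving 3α-Cl and 4β-OH.

Step 15
Reactants: 25 chlorohydrin; 21 angelic acid
Product: 26 bis-angelate (C5 and C8 esters, 6β-OTBS)
Conditions: 21, 2,4,6-trichlorobenzoyl chloride, Et3N, toluene, rt; then 25, 90 °C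
Reagents that add atoms: none
Why: The same mixed-anhydride esterification, in which the secondary C5 hydroxyl is the only acylable one because O6 is silylated and the C4 hydroxyl is tertiary, and the weakly basic, catalyst-free conditions keep the Z geometry and the chlorohydrin.

Step 16
Reactants: 26 bis-angelate (6β-OTBS)
Product: 27 de-epoxy target (free 6β-OH, C10=C11 alkene)
Conditions: HF·pyridine, pyridine, THF, 0 °C to rt
Reagents that add atoms: none
Why: Fluoride-mediated desilylation under buffered, weakly acidic conditions, which removes the silyl ether without closing the chlorohydrin to an epoxide or moving the C5 ester.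

Step 17
Reactants: 27 de-epoxy target
Product: 28 target CNP0158207.1
Conditions: D-fructose-derived Shi ketone (1 equiv), Oxone (2KHSO5·KHSO4·K2SO4), NaHCO3, Na2EDTA (aq), MeCN, 0 °C, pH about 8
Reagents that add atoms: Oxone (active component KHSO5), [K+].[O-]S(=O)(=O)OO
Why: Shi asymmetric epoxidation, in which the chiral dioxirane epoxidises the electron-rich trisubstituted C10=C11 alkene through a spiro transition state and the D-fructose-derived ketone should give the (10R) epoxide, while the electron-poor angelate alkenes and the hindered 1,1-disubstituted C7 alkene do not react and pH 8 spares the chlorohydrin.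

## Compound list

1 | (S)-carvone, (5S)-2-methyl-5-(prop-1-en-2-yl)cyclohex-2-en-1-one | CC1=CC[C@@H](CC1=O)C(C)=C | starting material
2 | carvone trimethylsilyl dienol ether (C5–OTMS, C5=C6 and C3=C4 double bonds, C1 unchanged) | C=C(C)[C@H]1CC=C(C)C(O[Si](C)(C)C)=C1 | intermediate
3 | trans-6-(trimethylsilyloxy)carvone (6α-OTMS) | C=C(C)[C@H]1CC=C(C)C(=O)[C@@H]1O[Si](C)(C)C | intermediate
4 | trans-6-hydroxycarvone, (5R,6R)-6-hydroxy-2-methyl-5-(prop-1-en-2-yl)cyclohex-2-en-1-one (6α-OH) | C=C(C)[C@H]1CC=C(C)C(=O)[C@@H]1O | intermediate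
5 | cis-6-(4-nitrobenzoyloxy)carvone (6β-ester, cis to the isopropenyl group) | C=C(C)[C@H]1CC=C(C)C(=O)[C@H]1OC(=O)c1ccc(cc1)[N+](=O)[O-] | intermediate
6 | cis-6-hydroxycarvone, (5R,6S)-6-hydroxy-2-methyl-5-(prop-1-en-2-yl)cyclohex-2-en-1-one (6β-OH) | C=C(C)[C@H]1CC=C(C)C(=O)[C@H]1O | intermediate
7 | cis-6-(tert-butyldimethylsilyloxy)carvone (6β-OTBS) | C=C(C)[C@H]1CC=C(C)C(=O)[C@H]1O[Si](C)(C)C(C)(C)C | intermediate
8 | (1R,5R,6S)-6-(tert-butyldimethylsilyloxy)-2-methyl-5-(prop-1-en-2-yl)cyclohex-2-en-1-ol (5β-OH, 6β-OTBS, all-cis with the isopropenyl group) | C=C(C)[C@H]1CC=C(C)[C@@H](O)[C@H]1O[Si](C)(C)C(C)(C)C | intermediate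
9 | bis-silyl ether: as 8 with 5β-OSiEt3 and 6β-OSi(t-Bu)Me2 | C=C(C)[C@H]1CC=C(C)[C@@H](O[Si](CC)(CC)CC)[C@H]1O[Si](C)(C)C(C)(C)C | intermediate
10 | C7 diol: as 9 with the isopropenyl group dihydroxylated to C(OH)(CH3)CH2OH (mixture of C7 epimers) | CC(O)(CO)[C@H]1CC=C(C)[C@@H](O[Si](CC)(CC)CC)[C@H]1O[Si](C)(C)C(C)(C)C | intermediate
11 | methyl ketone: acetyl group on C1, 5β-OTES, 6β-OTBS, C3=C4 | CC(=O)[C@H]1CC=C(C)[C@@H](O[Si](CC)(CC)CC)[C@H]1O[Si](C)(C)C(C)(C)C | intermediate
12 | hydrazone of 11 (C7=N–NH2) | CC(=NN)[C@H]1CC=C(C)[C@@H](O[Si](CC)(CC)CC)[C@H]1O[Si](C)(C)C(C)(C)C | intermediate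
13 | ring alkenyl iodide: 1-iodoethenyl group on C1, 5β-OTES, 6β-OTBS, C3=C4 | C=C(I)[C@H]1CC=C(C)[C@@H](O[Si](CC)(CC)CC)[C@H]1O[Si](C)(C)C(C)(C)C | intermediate
14 | isobutyraldehyde | CC(C)C=O | starting material
15 | 2-methylprop-1-en-1-yl trifluoromethanesulfonate | CC(C)=COS(=O)(=O)C(F)(F)F | intermediate
16 | vinylboronic acid pinacol ester | C=CB1OC(C)(C)C(C)(C)O1 | starting material
17 | alkenyllithium: as 13 with Li in place of I on C7 | [Li]C(=C)[C@H]1CC=C(C)[C@@H](O[Si](CC)(CC)CC)[C@H]1O[Si](C)(C)C(C)(C)C | intermediate
18 | lithium bis(alkenyl) pinacol ate complex: boron bears vinyl and the C7 alkenyl group | [Li+].C=C[B-]1(OC(C)(C)C(C)(C)O1)C(=C)[C@H]1CC=C(C)[C@@H](O[Si](CC)(CC)CC)[C@H]1O[Si](C)(C)C(C)(C)C | intermediate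
19 | (8S) C8 pinacol boronate: C7(=CH2)–C8H(Bpin)–C9H2–C10H=C11(CH3)2 chain on C1, 5β-OTES, 6β-OTBS, C3=C4 | C=C([C@H](CC=C(C)C)B1OC(C)(C)C(C)(C)O1)[C@H]1CC=C(C)[C@@H](O[Si](CC)(CC)CC)[C@H]1O[Si](C)(C)C(C)(C)C | intermediate
20 | (8S) allylic alcohol: as 19 with OH in place of Bpin | C=C([C@H](CC=C(C)C)O)[C@H]1CC=C(C)[C@@H](O[Si](CC)(CC)CC)[C@H]1O[Si](C)(C)C(C)(C)C | intermediate
21 | angelic acid, (Z)-2-methylbut-2-enoic acid | C/C=C(/C)C(=O)O | starting material
22 | C8 angelate: as 20 with the C8 oxygen esterified by (Z)-2-methylbut-2-enoate | C=C([C@H](CC=C(C)C)OC(=O)/C(C)=C\C)[C@H]1CC=C(C)[C@@H](O[Si](CC)(CC)CC)[C@H]1O[Si](C)(C)C(C)(C)C | intermediate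
23 | C8 angelate with free 5β-OH and 6β-OTBS | C=C([C@H](CC=C(C)C)OC(=O)/C(C)=C\C)[C@H]1CC=C(C)[C@@H](O)[C@H]1O[Si](C)(C)C(C)(C)C | intermediate
24 | 3β,4β-epoxide of 23 (epoxide cis to 5β-OH) | C=C([C@H](CC=C(C)C)OC(=O)/C(C)=C\C)[C@H]1C[C@H]2O[C@@]2(C)[C@@H](O)[C@H]1O[Si](C)(C)C(C)(C)C | intermediate
25 | chlorohydrin: 3α-Cl, 4β-OH (4α-CH3), 5β-OH, 6β-OTBS, C8 angelate | C=C([C@H](CC=C(C)C)OC(=O)/C(C)=C\C)[C@H]1C[C@H](Cl)[C@@](C)(O)[C@@H](O)[C@H]1O[Si](C)(C)C(C)(C)C | intermediate
26 | bis-angelate: as 25 with the C5 oxygen esterified by (Z)-2-methylbut-2-enoate | C=C([C@H](CC=C(C)C)OC(=O)/C(C)=C\C)[C@H]1C[C@H](Cl)[C@@](C)(O)[C@@H](OC(=O)/C(C)=C\C)[C@H]1O[Si](C)(C)C(C)(C)C | intermediate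
27 | de-epoxy target: as 26 with free 6β-OH, C10=C11 alkene | C=C([C@H](CC=C(C)C)OC(=O)/C(C)=C\C)[C@H]1C[C@H](Cl)[C@@](C)(O)[C@@H](OC(=O)/C(C)=C\C)[C@H]1O | intermediate
28 | CNP0158207.1, (1R,3S,4S,5S,6S,8S,10R) in the locants above | C=C([C@H](C[C@H]1OC1(C)C)OC(=O)/C(C)=C\C)[C@H]1C[C@H](Cl)[C@@](C)(O)[C@@H](OC(=O)/C(C)=C\C)[C@H]1O | target

## Step count and risks

Total: 17 steps. Longest linear sequence: 16 steps, from (S)-carvone 1 to target 28 through steps 1–7 and 9–17; step 8 is a one-step side branch to triflate 15.

The three steps most likely to fail: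

1. **Step 9 (key step).** What may go wrong:
   - Facial control at C8 is eroded by the crowded, chiral migrating group.
   - Direct transmetallation (Suzuki-type C7–C10 coupling) outruns the 1,2-shift.
   - A silyl group shifts from O6 to C7 if the alkenyllithium warms before it is captured by the boronate.

   Fallback, setting out from 13 and coming back at 20: 13 is lithiated as before (t-BuLi, Et2O, −78 °C) to 17. It is acylated with the Weinreb amide N-methoxy-N,4-dimethylpent-3-enamide F1, prepared from commercial 4-methylpent-3-enoic acid, MeNHOMe·HCl and carbonyldiimidazole. This gives the cross-conjugated C8 dienone F2 and forms C7–C8 by acyl substitution. Corey–Bakshi–Shibata reduction of F2 with the (R)-2-methyl oxazaborolidine and BH3·SMe2 at low temperature, with the branched alkenyl group as the large substituent, should then set (8S) and give alcohol 20.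

2. **Step 2.** What may go wrong: the crowded C6 oxyphosphonium eliminates or is displaced incompletely, so inversion is partial.

   Fallback, setting out from 4 and coming back at 5: the redox condensation is replaced by a two-stage sulfonate displacement. Tf2O and pyridine (CH2Cl2, −20 °C) convert 4 into the α-keto triflate F3. Caesium 4-nitrobenzoate with 18-crown-6 in toluene displaces it at C6 with inversion, giving ester 5, which is methanolysed to 6 as in step 2.

3. **Step 6.** What may go wrong: chemoselectivity between the two alkenes is lost, with dihydroxylation and cleavage of the ring C3=C4 bond.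

   Fallback, setting out from 7 and coming back at 11: the side-chain alkene is oxidised while the ring alkene is still deactivated by the enone carbonyl. OsO4 (cat.) and N-methylmorpholine N-oxide in acetone/H2O dihydroxylate only the isopropenyl group of 7 to give the enone diol F4. Luche reduction (NaBH4, CeCl3·7H2O, MeOH, −78 °C) gives the triol F5 with 5β-OH as in step 4. NaIO4 cleaves its 1,2-diol to the hydroxy methyl ketone F6. TESCl and imidazole then give 11.

## Further compounds

F1 | step 9 | N-methoxy-N,4-dimethylpent-3-enamide | CC(C)=CCC(=O)N(C)OC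
F2 | step 9 | C8 dienone: C7(=CH2)–C8(=O)–C9H2–C10H=C11(CH3)2 chain on C1, 5β-OTES, 6β-OTBS, C3=C4 | C=C(C(=O)CC=C(C)C)[C@H]1CC=C(C)[C@@H](O[Si](CC)(CC)CC)[C@H]1O[Si](C)(C)C(C)(C)C
F3 | step 2 | trans-6-(trifluoromethanesulfonyloxy)carvone (6α-OTf) | C=C(C)[C@H]1CC=C(C)C(=O)[C@@H]1OS(=O)(=O)C(F)(F)F
F4 | step 6 | enone diol: as 7 with the isopropenyl group dihydroxylated (mixture of C7 epimers) | CC(O)(CO)[C@H]1CC=C(C)C(=O)[C@H]1O[Si](C)(C)C(C)(C)C
F5 | step 6 | triol: as F4 with the C5 carbonyl reduced to 5β-OH | CC(O)(CO)[C@H]1CC=C(C)[C@@H](O)[C@H]1O[Si](C)(C)C(C)(C)C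
F6 | step 6 | hydroxy methyl ketone: acetyl group on C1, 5β-OH, 6β-OTBS | CC(=O)[C@H]1CC=C(C)[C@@H](O)[C@H]1O[Si](C)(C)C(C)(C)C
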